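A small charge is what you have to forecast here: the midnight flask starts with 0.100 M of starting material, less than either earlier run, with the same free catalyst.

| setting | summer | dawn | midnight |
|---|---|---|---|
| starting material | 0.200 M | 0.600 M | 0.100 M |
| free catalyst | 0.00400 M | 0.00400 M | 0.00400 M |
| time |  |  | 43 min |

| run | time / min | [target] / M |
|---|---|---|
| summer run | 1.7 | 1 × 10⁻⁴ |
| summer run | 2.9 | 0.0026 |
| summer run | 5.0 | 0.0112 |
| summer run | 8.6 | 0.0161 |
| summer run | 15 | 0.0354 |
| summer run | 25 | 0.0507 |
| summer run | 43 | 0.0656 |
| dawn run | 1.7 | 0.0018 |
| dawn run | 2.9 | 0.0061 |
| dawn run | 5.0 | 0.0213 |
| dawn run | 8.6 | 0.0472 |
| dawn run | 15 | 0.0958 |
| dawn run | 25 | 0.1554 |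
| dawn run | 43 | 0.2142 |

(each reading ± 0.002 M)

1. how the opening rate goes with [starting material] round the charge of the summer run: the exponent of the rate at two percent of starting material gone to target (one fixed amount of target, the same in the runs compared)
2. target in the midnight run at 43 min, as a share of the starting material charged

- Overall: starting material -> target, with free catalyst as catalyst.
- Constant volume, constant temperature.
- What is held in complexes is read along with the free species.
- An order is taken over about fifteen percent of the charge, up and down.

Take the share of the charge that has become target at one fixed time, and compare the runs. At 43 min the summer run shows 32.8% and the dawn run 35.7%, so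

share exponent = ln(dawn share / summer share) / ln(dawn charge / summer charge) = 0.0771

This share exponent, the power of the charge that the share at a fixed time follows, comes close to the rate order minus one while little has turned, provided the catalyst and its clock are alike in the runs compared; at shares like these, an order above one gives an exponent below that value. Carried down, it puts the midnight flask at 31.1%.

But that exponent is an average over charges above the midnight one. At 15 min the same reckoning on the summer and dawn runs gives −0.0938, so the exponent rose by 0.171 with time, against a scatter of 0.0620. It is a faint reading, but it hints that the order climbs as starting material falls.

So I solve both ends. One end keeps 0.0771. At the other, which is my guess, two molecules of starting material must meet on the catalyst: the order is 2, and with the same catalyst clock the ratio of turned to unturned starting material goes in step with the charge, so the summer ratio 0.488 falls to 0.244 at midnight, which is a share of 19.6% and an exponent of 0.742. Joining them at the middle exponent, which is a judgement and not a measurement: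

midnight share = summer share × (midnight charge / summer charge)^0.409 = 24.7%

For the order at the summer charge I take one plus the early exponent, 0.906, though that belongs to a fixed time and not to a fixed amount of target.

The forecast gives 0.7 and 34%, holding that “the reaction is close to first order in starting material”. My midnight share is lower.

The flask gives an order of 0.93 and a midnight share of 24.0%.

    active catalyst + starting material ⇌ catalyst-substrate complex, settled at all times (1.120 M⁻¹)
    catalyst-substrate complex + starting material ⇌ doubly bound catalyst, settled at all times (10.60 M⁻¹)
    doubly bound catalyst → target + catalyst-substrate complex (3.306 min⁻¹)
    target → decomposed product (0.01686 min⁻¹)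
    free catalyst → active catalyst (0.3054 min⁻¹)

The power-law fit to the summer and dawn runs left residuals of 3.8 in units of the scatter and gave 34.5% for the midnight run. Between the midnight and summer charges the share exponent comes to 0.451, larger than the 0.0771 between summer and dawn, and the midnight share is 24.0% where the summer-to-dawn exponent gave 31.1%.

The data are simulated from invented constants; noise was put on by code.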